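**Retrosynthetic overview**
- Target 21 comes from silyl enol ether 16: the ring C3=C4 alkene is a former silyl enol ether (via triflate 18, then reduction), the isopropenyl group a methylenated acetyl group, and the propanoic acid chain a formyl group extended by two carbons with Meldrum's acid.
- Key disconnection: the cyclohexene ring is cut at C1–C2 and C5–C6 (Diels–Alder retron) into diene 6 (ring carbons C2–C5, already carrying the coumarin ether) and dienophile 9 (ring carbons C1 and C6, with trans formyl and acetyl groups).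
- Enabling feature: the trisubstituted C3=C4 double bond lies across the six-membered ring from the vicinal pair C1 (quaternary: CH3 and chain) and C6 (H and isopropenyl), and both of these carry a carbon substituent that can be a carbonyl group.
- A silyloxy group placed temporarily on C4 polarises the diene so that the regiochemistry is fixed; it is removed in steps 9 and 10.
- Ring order: the coumarin bicycle is bought as 7-hydroxycoumarin; the cyclohexene is the only ring made, in step 5, which sets all three stereocentres.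

Key step: step 5

Assumption: the (R)-configured oxazaborolidinium catalyst is taken to shield the C2-Re face of the formyl-bound enal, as in the accepted formyl C–H···O binding model for 2-substituted acroleins; if the adduct proved antipodal, the (S)-catalyst would be used with no other change.

**Step 1**
Reactants: 1 7-hydroxycoumarin; 2 allyl bromide
Product: 3 7-(allyloxy)coumarin
Conditions: K2CO3, acetone, reflux
Reagents that add atoms: none
Why: Williamson ether synthesis, in which the phenoxide of 1 displaces bromide from the primary allylic halide by SN2.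

**Step 2**
Reactants: 3 7-(allyloxy)coumarin; 4 3-methylbut-3-en-2-one
Product: 5 (E)-enone 7-{[(2E)-3-methyl-4-oxopent-2-en-1-yl]oxy}coumarin
Conditions: second-generation Hoveyda–Grubbs catalyst RuCl2(H2IMes)(=CH-C6H4-2-OiPr) (5 mol %; H2IMes = 1,3-bis(2,4,6-trimethylphenyl)imidazolidin-2-ylidene), 4 (5 equiv), CH2Cl2, 40 °C
Reagents that add atoms: none
Why: Olefin cross-metathesis between a terminal allyl ether and an excess of a non-dimerising 1,1-disubstituted enone should give the trisubstituted enone as the thermodynamically favoured E isomer (acyl trans to CH2OAr) with loss of ethene, the electron-poor endocyclic coumarin alkene taking no part.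

**Step 3**
Reactants: 5 (E)-enone
Product: 6 2-silyloxydiene 7-{[(2E)-3-methyl-4-(triisopropylsilyloxy)penta-2,4-dien-1-yl]oxy}coumarin
Conditions: iPr3SiOTf, Et3N, CH2Cl2, 0 °C
Reagents that add atoms: triisopropylsilyl trifluoromethanesulfonate, CC(C)[Si](C(C)C)(C(C)C)OS(=O)(=O)C(F)(F)F
Why: Soft enolisation and O-silylation of the methyl ketone at its CH3 group should give the cross-conjugated 2-silyloxydiene with the E trisubstituted alkene unchanged.

**Step 4**
Reactants: 7 2,4-dimethylfuran
Product: 9 (2E)-2-methyl-4-oxopent-2-enal, via (2Z)-2-methyl-4-oxopent-2-enal 8 (not isolated)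
Conditions: N-bromosuccinimide, NaHCO3, acetone/H2O (10:1), −15 °C; then pyridine, 23 °C
Reagents that add atoms: water, O
Why: Oxidative ring opening of the furan (bromonium-induced addition of water, then loss of HBr) gives the cis-enedione, which pyridine should isomerise by addition–elimination to the more stable E isomer with formyl and acetyl trans.

**Step 5**
Reactants: 6 2-silyloxydiene; 9 (2E)-2-methyl-4-oxopent-2-enal
Product: 10 Diels–Alder adduct (1S,2R,6S)-6-acetyl-1,3-dimethyl-2-(coumarin-7-yloxymethyl)-4-(triisopropylsilyloxy)cyclohex-3-ene-1-carbaldehyde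
Conditions: (R)-1-(2-methylphenyl)-3,3-diphenyltetrahydro-1H,3H-pyrrolo[1,2-c][1,3,2]oxazaborole (20 mol %), HNTf2 (18 mol %), CH2Cl2, −78 to −40 °C; Et3N quench
Reagents that add atoms: none
Why: The triflimide-activated oxazaborolidine binds the formyl oxygen of 9 (formyl C–H···O contact, s-trans enal) and the electron-rich 2-silyloxydiene 6 adds across the C2=C3 bond of 9 in a concerted, asynchronous normal-demand [4+2] cycloaddition whose leading bond runs from the diene CH2 terminus to C3 of 9; the closest known reaction type is the oxazaborolidinium-catalysed Diels–Alder reaction of 2-substituted acroleins with 2-silyloxybuta-1,3-dienes. The cyclohexene ring is the only ring closed, by intermolecular suprafacial–suprafacial [4+2] closure that forms C5–C6 and C1–C2 of 10 and leaves the new double bond as the C3=C4 silyl enol ether. Regioselectivity is secured by the silyloxy group, which makes the CH2 terminus the nucleophilic end of the diene ("para" orientation, reinforced by the "ortho" effect of the CH2OAr-bearing terminus), and by catalyst binding to the aldehyde in preference to the ketone, which makes C3 of 9 the electrophilic end. The C1/C6 relationship (methyl cis to acetyl) follows stereospecifically from the E geometry of 9, and the C1/C2 relationship (CH2OAr cis to methyl and acetyl) from the E geometry of 6 combined with the transition state that places acetyl and methyl endo and the bulky catalyst-bound formyl group exo, the usual topography of 2-methyl-substituted acroleins. The absolute configuration is controlled by the catalyst, whose cis phenyl group covers one face of the bound enal so that the diene adds to the C2-Si face and C1 of 10 becomes S, with C2 and C6 then following as R and S.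

**Step 6**
Reactants: 10 Diels–Alder adduct; 11 Meldrum's acid
Product: 13 5-alkyl Meldrum's acid, via alkylidene Meldrum's acid 12 (not isolated)
Conditions: L-proline (10 mol %), diethyl 2,6-dimethyl-1,4-dihydropyridine-3,5-dicarboxylate (Hantzsch ester, 1.1 equiv), CH2Cl2, 23 °C
Reagents that add atoms: none
Why: In this three-component reductive alkylation (Knoevenagel condensation, then conjugate transfer hydrogenation by the Hantzsch ester) the non-enolisable formyl group should condense far faster than the branched methyl ketone, and the alkylidene Meldrum's acid is the only C=C electrophilic enough to accept hydride, so the coumarin, the ketone and the silyl enol ether stay intact and no stereocentre is touched.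

**Step 7**
Reactants: 13 5-alkyl Meldrum's acid
Product: 15 keto methyl ester, via malonic half-ester 14 (not isolated)
Conditions: MeOH/pyridine (4:1), 90 °C (sealed tube)
Reagents that add atoms: methanol, CO
Why: Decarboxylative esterification: methanolysis of the Meldrum's acid ring (loss of acetone) gives the malonic half-ester, which should decarboxylate thermally in pyridine, a base too weak to enolise the hindered ketone at C6.

**Step 8**
Reactants: 15 keto methyl ester
Product: 16 isopropenyl silyl enol ether ester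
Conditions: Zn, CH2Br2, TiCl4 (Lombardo reagent, pre-formed in THF), CH2Cl2, 0 to 23 °C
Reagents that add atoms: dibromomethane, BrCBr
Why: Lombardo methylenation with the non-basic Zn/Ti methylene reagent should olefinate the hindered, enolisable ketone without epimerising C6 and without touching the ester, the coumarin lactone or the silyl enol ether.

**Step 9**
Reactants: 16 isopropenyl silyl enol ether ester
Product: 18 vinyl triflate, via cesium enolate 17 (not isolated)
Conditions: CsF, PhNTf2, 1,2-dimethoxyethane, 23 °C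
Reagents that add atoms: N-phenylbis(trifluoromethanesulfonimide), O=S(=O)(N(c1ccccc1)S(=O)(=O)C(F)(F)F)C(F)(F)F
Why: Fluoride-triggered desilylation should unmask the enolate regiospecifically (no other ketone is left to scramble it), and O-sulfonylation by PhNTf2 fixes the double bond between C3 and C4 as the enol triflate.

**Step 10**
Reactants: 18 vinyl triflate
Product: 19 methyl ester of the target
Conditions: Pd(OAc)2 (5 mol %), PPh3 (10 mol %), Et3N, HCO2H, DMF, 60 °C
Reagents that add atoms: none
Why: Palladium-catalysed formate reduction of a vinyl triflate (Cacchi reduction), in which zerovalent palladium inserts into the C–OTf bond and formate delivers hydride with loss of CO2, should replace OTf by H without moving the alkene.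

**Step 11**
Reactants: 19 methyl ester of the target
Product: 21 target acid CNP0103683.1, via lithium carboxylate 20 (not isolated)
Conditions: LiOH, THF/H2O (3:1), 0 to 23 °C; then 1 M HCl to pH 3
Reagents that add atoms: lithium hydroxide, [Li+].[OH-]
Why: Ester saponification by hydroxide followed by acidification, which should also reclose any coumarin lactone opened reversibly to the cis-coumarinate, with no epimerisable stereocentre present.

**Compound list**
1 | 7-hydroxy-2H-chromen-2-one (7-hydroxycoumarin) | Oc1ccc2ccc(=O)oc2c1 | starting material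
2 | 3-bromoprop-1-ene (allyl bromide) | C=CCBr | starting material
3 | 7-(prop-2-en-1-yloxy)-2H-chromen-2-one | C=CCOc1ccc2ccc(=O)oc2c1 | intermediate
4 | 3-methylbut-3-en-2-one | CC(=O)C(C)=C | starting material
5 | 7-{[(2E)-3-methyl-4-oxopent-2-en-1-yl]oxy}-2H-chromen-2-one | CC(=O)/C(C)=C/COc1ccc2ccc(=O)oc2c1 | intermediate
6 | 7-{[(2E)-3-methyl-4-{[tri(propan-2-yl)silyl]oxy}penta-2,4-dien-1-yl]oxy}-2H-chromen-2-one | C=C(O[Si](C(C)C)(C(C)C)C(C)C)/C(C)=C/COc1ccc2ccc(=O)oc2c1 | intermediate
7 | 2,4-dimethylfuran | Cc1cc(C)co1 | starting material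
8 | (2Z)-2-methyl-4-oxopent-2-enal | CC(=O)/C=C(C)\C=O | intermediate
9 | (2E)-2-methyl-4-oxopent-2-enal | CC(=O)/C=C(C)/C=O | intermediate
10 | (1S,2R,6S)-6-acetyl-1,3-dimethyl-2-{[(2-oxo-2H-chromen-7-yl)oxy]methyl}-4-{[tri(propan-2-yl)silyl]oxy}cyclohex-3-ene-1-carbaldehyde | CC(=O)[C@H]1CC(O[Si](C(C)C)(C(C)C)C(C)C)=C(C)[C@@H](COc2ccc3ccc(=O)oc3c2)[C@]1(C)C=O | intermediate
11 | 2,2-dimethyl-1,3-dioxane-4,6-dione (Meldrum's acid) | CC1(C)OC(=O)CC(=O)O1 | starting material
12 | 5-{[(1S,2S,6S)-6-acetyl-1,3-dimethyl-2-{[(2-oxo-2H-chromen-7-yl)oxy]methyl}-4-{[tri(propan-2-yl)silyl]oxy}cyclohex-3-en-1-yl]methylidene}-2,2-dimethyl-1,3-dioxane-4,6-dione | CC(=O)[C@H]1CC(O[Si](C(C)C)(C(C)C)C(C)C)=C(C)[C@@H](COc2ccc3ccc(=O)oc3c2)[C@]1(C)C=C4C(=O)OC(C)(C)OC4=O | intermediate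
13 | 5-{[(1S,2S,6S)-6-acetyl-1,3-dimethyl-2-{[(2-oxo-2H-chromen-7-yl)oxy]methyl}-4-{[tri(propan-2-yl)silyl]oxy}cyclohex-3-en-1-yl]methyl}-2,2-dimethyl-1,3-dioxane-4,6-dione | CC(=O)[C@H]1CC(O[Si](C(C)C)(C(C)C)C(C)C)=C(C)[C@@H](COc2ccc3ccc(=O)oc3c2)[C@]1(C)CC4C(=O)OC(C)(C)OC4=O | intermediate
14 | 2-{[(1S,2S,6S)-6-acetyl-1,3-dimethyl-2-{[(2-oxo-2H-chromen-7-yl)oxy]methyl}-4-{[tri(propan-2-yl)silyl]oxy}cyclohex-3-en-1-yl]methyl}-3-methoxy-3-oxopropanoic acid (malonate carbon unassigned) | CC(=O)[C@H]1CC(O[Si](C(C)C)(C(C)C)C(C)C)=C(C)[C@@H](COc2ccc3ccc(=O)oc3c2)[C@]1(C)CC(C(=O)O)C(=O)OC | intermediate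
15 | methyl 3-[(1S,2S,6S)-6-acetyl-1,3-dimethyl-2-{[(2-oxo-2H-chromen-7-yl)oxy]methyl}-4-{[tri(propan-2-yl)silyl]oxy}cyclohex-3-en-1-yl]propanoate | CC(=O)[C@H]1CC(O[Si](C(C)C)(C(C)C)C(C)C)=C(C)[C@@H](COc2ccc3ccc(=O)oc3c2)[C@]1(C)CCC(=O)OC | intermediate
16 | methyl 3-[(1R,2S,6R)-1,3-dimethyl-2-{[(2-oxo-2H-chromen-7-yl)oxy]methyl}-6-(prop-1-en-2-yl)-4-{[tri(propan-2-yl)silyl]oxy}cyclohex-3-en-1-yl]propanoate | C=C(C)[C@H]1CC(O[Si](C(C)C)(C(C)C)C(C)C)=C(C)[C@@H](COc2ccc3ccc(=O)oc3c2)[C@]1(C)CCC(=O)OC | intermediate
17 | cesium (3S,4R,5R)-4-(3-methoxy-3-oxopropyl)-2,4-dimethyl-3-{[(2-oxo-2H-chromen-7-yl)oxy]methyl}-5-(prop-1-en-2-yl)cyclohex-1-en-1-olate | C=C(C)[C@H]1CC([O-])=C(C)[C@@H](COc2ccc3ccc(=O)oc3c2)[C@]1(C)CCC(=O)OC.[Cs+] | intermediate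
18 | methyl 3-[(1R,2S,6R)-1,3-dimethyl-2-{[(2-oxo-2H-chromen-7-yl)oxy]methyl}-6-(prop-1-en-2-yl)-4-[(trifluoromethanesulfonyl)oxy]cyclohex-3-en-1-yl]propanoate | C=C(C)[C@H]1CC(OS(=O)(=O)C(F)(F)F)=C(C)[C@@H](COc2ccc3ccc(=O)oc3c2)[C@]1(C)CCC(=O)OC | intermediate
19 | methyl 3-[(1R,2R,6R)-1,3-dimethyl-2-{[(2-oxo-2H-chromen-7-yl)oxy]methyl}-6-(prop-1-en-2-yl)cyclohex-3-en-1-yl]propanoate | C=C(C)[C@H]1CC=C(C)[C@@H](COc2ccc3ccc(=O)oc3c2)[C@]1(C)CCC(=O)OC | intermediate
20 | lithium 3-[(1R,2R,6R)-1,3-dimethyl-2-{[(2-oxo-2H-chromen-7-yl)oxy]methyl}-6-(prop-1-en-2-yl)cyclohex-3-en-1-yl]propanoate | C=C(C)[C@H]1CC=C(C)[C@@H](COc2ccc3ccc(=O)oc3c2)[C@]1(C)CCC(=O)[O-].[Li+] | intermediate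
21 | 3-[(1R,2R,6R)-1,3-dimethyl-2-{[(2-oxo-2H-chromen-7-yl)oxy]methyl}-6-(prop-1-en-2-yl)cyclohex-3-en-1-yl]propanoic acid (CNP0103683.1) | C=C(C)[C@H]1CC=C(C)[C@@H](COc2ccc3ccc(=O)oc3c2)[C@]1(C)CCC(=O)O | target

**Step count and risks**

Total step count: 11. Longest linear sequence: 10 steps (steps 1, 2, 3, 5, 6, 7, 8, 9, 10, 11); step 4 is a one-step branch.

Steps most likely to fail, riskiest first:

Step 5. The cycloaddition may proceed through the alternative topography with the catalyst-bound formyl group endo, or on the wrong face, and the strongly acidic catalyst may strip the silyl group from the dienol ether or stop the reaction at the open-chain Mukaiyama–Michael stage. The fallback sets out from 6 and 9 and drops the chiral catalyst. A thermal cycloaddition (toluene, 40–60 °C, no Lewis acid) relies on the intrinsic exo-formyl and endo-acetyl preference of the 2-methyl-substituted enal and on the same silyloxy-controlled regiochemistry, and should give the racemic adduct F1. Preparative chromatography on an amylose tris(3,5-dimethylphenylcarbamate) stationary phase then separates the enantiomers and returns the route to 10.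

Step 6. Condensation at the neopentyl-type aldehyde may be slow, which would let amine-mediated intramolecular aldol or Michael cyclisation of the neighbouring acetyl group compete. The fallback sets out from 10 and builds the chain without a Knoevenagel step. Wittig olefination with (triphenylphosphoranylidene)acetaldehyde (toluene, 80 °C, neutral) should give the (E)-enal F2. Iminium-mediated transfer hydrogenation (Hantzsch ester, dibenzylammonium trifluoroacetate, THF), which reduces only the enal C=C, should give the saturated aldehyde F3. Pinnick oxidation (NaClO2, NaH2PO4, 2-methylbut-2-ene, tBuOH/H2O) should give the carboxylic acid F4, and esterification with (trimethylsilyl)diazomethane in MeOH/toluene returns the route to 15.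

Step 9. Fluoride cleavage of the hindered tetrasubstituted silyl enol ether may be sluggish, and the liberated enolate may be protonated to the ketone (or displace the aryloxide intramolecularly) faster than it is sulfonylated. The fallback sets out from 16 and makes the ketone on purpose. Buffered desilylation (Bu4NF, AcOH, THF, 0 °C) should give the ring ketone F5 as a mixture of C3 epimers. Enol triflate formation under thermodynamic control (Tf2O, 2,6-di-tert-butyl-4-methylpyridine, CH2Cl2, 0 °C), which favours the more substituted C3=C4 enol triflate, returns the route to 18.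

**Further compounds**
F1 | step 5 | racemic 6-acetyl-1,3-dimethyl-2-{[(2-oxo-2H-chromen-7-yl)oxy]methyl}-4-{[tri(propan-2-yl)silyl]oxy}cyclohex-3-ene-1-carbaldehyde (1S,2R,6S and 1R,2S,6R enantiomers) | CC(=O)[C@H]1CC(O[Si](C(C)C)(C(C)C)C(C)C)=C(C)[C@@H](COc2ccc3ccc(=O)oc3c2)[C@]1(C)C=O.CC(=O)[C@@H]1CC(O[Si](C(C)C)(C(C)C)C(C)C)=C(C)[C@H](COc2ccc3ccc(=O)oc3c2)[C@@]1(C)C=O
F2 | step 6 | (2E)-3-[(1S,2S,6S)-6-acetyl-1,3-dimethyl-2-{[(2-oxo-2H-chromen-7-yl)oxy]methyl}-4-{[tri(propan-2-yl)silyl]oxy}cyclohex-3-en-1-yl]prop-2-enal | CC(=O)[C@H]1CC(O[Si](C(C)C)(C(C)C)C(C)C)=C(C)[C@@H](COc2ccc3ccc(=O)oc3c2)[C@]1(C)/C=C/C=O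
F3 | step 6 | 3-[(1S,2S,6S)-6-acetyl-1,3-dimethyl-2-{[(2-oxo-2H-chromen-7-yl)oxy]methyl}-4-{[tri(propan-2-yl)silyl]oxy}cyclohex-3-en-1-yl]propanal | CC(=O)[C@H]1CC(O[Si](C(C)C)(C(C)C)C(C)C)=C(C)[C@@H](COc2ccc3ccc(=O)oc3c2)[C@]1(C)CCC=O
F4 | step 6 | 3-[(1S,2S,6S)-6-acetyl-1,3-dimethyl-2-{[(2-oxo-2H-chromen-7-yl)oxy]methyl}-4-{[tri(propan-2-yl)silyl]oxy}cyclohex-3-en-1-yl]propanoic acid | CC(=O)[C@H]1CC(O[Si](C(C)C)(C(C)C)C(C)C)=C(C)[C@@H](COc2ccc3ccc(=O)oc3c2)[C@]1(C)CCC(=O)O
F5 | step 9 | methyl 3-[(1R,2R,6R)-1,3-dimethyl-4-oxo-2-{[(2-oxo-2H-chromen-7-yl)oxy]methyl}-6-(prop-1-en-2-yl)cyclohexyl]propanoate (mixture of C3 epimers) | C=C(C)[C@H]1CC(=O)C(C)[C@@H](COc2ccc3ccc(=O)oc3c2)[C@]1(C)CCC(=O)OC
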